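## Retrosynthetic overview

- The target is two benzophenones joined by a CH2. Ring A (left 2,6-dihydroxy-4-methoxyphenyl, carrying the CH2) is bonded to ring C (2,4-dihydroxy-6-methylphenyl). Ring B (right; C1 CH2, C2 OMe, C3 H, C4 OH, C5 aroyl, C6 OH) is bonded to ring D (4-hydroxy-2-methoxy-6-methylphenyl).
- Enabling feature: on ring B the ketone carbon on C5 sits directly beside the free hydroxyl on C4 and has the C6 oxygen on its other side. This ortho-hydroxyaryl ketone is what a C4–C5 aryne of ring B takes up from the ring D carboxylic acid, and the C6 oxygen fixes the orientation.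
- Last disconnection (key step): ring B C5–C(=O) together with C4–O, by fluoride-induced aryne generation from a 2-silylaryl triflate already holding rings A, C and B, and formal insertion into the C–O bond of the ring D benzoic acid. Global debenzylation follows.
- Before that: A–CH2–B by ortho-quinone methide C-alkylation (ring B Mannich base plus the A–C acylphloroglucinol); the A–C ketone by aryl Grignard addition and oxidation; the silyl triflate by bromine–lithium exchange and retro-Brook shift. One aryl bromide (4) serves both ring A (Grignard precursor) and ring B (C5 handle).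
- No ring of the target is built: rings A and B come from 5-methoxyresorcinol, rings C and D from 2,4-dihydroxy-6-methylbenzaldehyde. The only ring closed is a transient four-membered benzoxete in the key step.

Key step: step 18

Assumption: the target has no stereocentre; the only stereocentre on the route (carbinol 8) forms racemic and is removed by oxidation. (Chloromethylene)dimethyliminium chloride is used as the commercial salt.

## Route

Step 1
Reactants: 1 5-methoxybenzene-1,3-diol
Product: 2 1-methoxy-3,5-bis(methoxymethoxy)benzene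
Conditions: MOMCl, i-Pr2NEt, CH2Cl2, 0 °C → rt
Reagents that add atoms: chloromethyl methyl ether, COCCl
Why: Williamson-type O-alkylation of both phenols installs two acetal ethers that later direct lithiation to the carbon between them.

Step 2
Reactants: 2 1-methoxy-3,5-bis(methoxymethoxy)benzene
Product: 4 2-bromo-5-methoxy-1,3-bis(methoxymethoxy)benzene, via aryllithium 3 (not isolated)
Conditions: n-BuLi, THF, 0 °C; then BrCCl2CCl2Br, −78 °C → rt
Reagents that add atoms: 1,2-dibromo-1,1,2,2-tetrachloroethane, BrC(Cl)(Cl)C(Cl)(Cl)Br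
Why: Directed ortho-metalation should occur at the carbon flanked by both MOM ethers (stronger directors than OMe), and electrophilic bromination of the aryllithium puts bromine there without regiochemical ambiguity, giving the bromide used for both ring A and ring B.

Step 3
Reactants: 5 2,4-dihydroxy-6-methylbenzaldehyde
Product: 6 2,4-bis(benzyloxy)-6-methylbenzaldehyde
Conditions: BnBr, K2CO3, DMF, 60 °C
Reagents that add atoms: benzyl bromide, BrCc1ccccc1
Why: Williamson benzylation of both phenols, the chelated ortho-hydroxyl reacting in DMF with heating.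

Step 4
Reactants: 4 2-bromo-5-methoxy-1,3-bis(methoxymethoxy)benzene; 6 2,4-bis(benzyloxy)-6-methylbenzaldehyde
Product: 8 [2,4-bis(benzyloxy)-6-methylphenyl][4-methoxy-2,6-bis(methoxymethoxy)phenyl]methanol (racemic), via Grignard reagent 7 (not isolated)
Conditions: Mg turnings (I2 cat.), THF, 50 °C; then 6, 0 °C → rt; H2O
Reagents that add atoms: none
Why: Magnesium insertion into the electron-rich aryl bromide (as for 2,4,6-trialkoxyphenylmagnesium bromides) and Grignard 1,2-addition to the aldehyde give the carbinol, whose stereocentre forms racemic and is removed in step 5.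

Step 5
Reactants: 8 [2,4-bis(benzyloxy)-6-methylphenyl][4-methoxy-2,6-bis(methoxymethoxy)phenyl]methanol
Product: 9 [2,4-bis(benzyloxy)-6-methylphenyl][4-methoxy-2,6-bis(methoxymethoxy)phenyl]methanone
Conditions: IBX, EtOAc, 75 °C
Reagents that add atoms: none
Why: IBX oxidation of the doubly benzylic secondary alcohol under neutral conditions should spare the MOM and benzyl ethers.

Step 6
Reactants: 9 [2,4-bis(benzyloxy)-6-methylphenyl][4-methoxy-2,6-bis(methoxymethoxy)phenyl]methanone
Product: 10 [2,4-bis(benzyloxy)-6-methylphenyl](2,6-dihydroxy-4-methoxyphenyl)methanone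
Conditions: HCl (3 M aq.), MeOH–THF, 50 °C
Reagents that add atoms: none
Why: Acid-catalysed acetal exchange cleaves both MOM ethers while the benzyl ethers stay, exposing ring A as a nucleophilic acylphloroglucinol.

Step 7
Reactants: 4 2-bromo-5-methoxy-1,3-bis(methoxymethoxy)benzene
Product: 11 2-bromo-5-methoxybenzene-1,3-diol
Conditions: HCl (3 M aq.), MeOH, 50 °C
Reagents that add atoms: none
Why: Acidic acetal cleavage frees both phenols of the symmetric bromoresorcinol.

Step 8
Reactants: 11 2-bromo-5-methoxybenzene-1,3-diol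
Product: 13 3-bromo-2,4-dihydroxy-6-methoxybenzaldehyde, via iminium chloride 12 (not isolated)
Conditions: (chloromethylene)dimethyliminium chloride, MeCN, 0 °C → rt; then H2O, 50 °C
Reagents that add atoms: (chloromethylene)dimethyliminium chloride, C[N+](C)=CCl.[Cl-]; water, O
Why: Vilsmeier–Haack formylation can only occur at the two equivalent open positions, and the iminium formed deactivates the ring against a second formylation.

Step 9
Reactants: 13 3-bromo-2,4-dihydroxy-6-methoxybenzaldehyde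
Product: 14 4-(allyloxy)-3-bromo-2-hydroxy-6-methoxybenzaldehyde
Conditions: allyl bromide (1.05 equiv), K2CO3, acetone, rt
Reagents that add atoms: allyl bromide, C=CCBr
Why: Regioselective Williamson alkylation of the more acidic, unchelated 4-hydroxyl, the 2-hydroxyl being held in a hydrogen bond to the aldehyde; this distinguishes the two oxygens of ring B.

Step 10
Reactants: 14 4-(allyloxy)-3-bromo-2-hydroxy-6-methoxybenzaldehyde
Product: 16 3-(allyloxy)-2-bromo-6-[(dimethylamino)methyl]-5-methoxyphenol, via iminium acetate 15 (not isolated)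
Conditions: Me2NH (2 M in THF), AcOH, NaBH(OAc)3, ClCH2CH2Cl, rt
Reagents that add atoms: dimethylamine, CNC
Why: Reductive amination gives a phenolic Mannich base, a stable precursor of an ortho-quinone methide.

Step 11
Reactants: 16 3-(allyloxy)-2-bromo-6-[(dimethylamino)methyl]-5-methoxyphenol; 10 [2,4-bis(benzyloxy)-6-methylphenyl](2,6-dihydroxy-4-methoxyphenyl)methanone
Product: 18 [2,4-bis(benzyloxy)-6-methylphenyl](3-{[4-(allyloxy)-3-bromo-2-hydroxy-6-methoxyphenyl]methyl}-2,6-dihydroxy-4-methoxyphenyl)methanone, via ortho-quinone methide 17 (not isolated)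
Conditions: 10 (2 equiv), 1,4-dioxane, 100 °C, N2 stream
Reagents that add atoms: none
Why: Thermal loss of dimethylamine gives the ortho-quinone methide, which the acidic acylphloroglucinol ring A (two equivalent open positions, far more nucleophilic than benzyl-capped ring C) should trap by conjugate C-alkylation and rearomatisation, the known way to unsymmetrical methylene-bridged acylphloroglucinols.

Step 12
Reactants: 18 [2,4-bis(benzyloxy)-6-methylphenyl](3-{[4-(allyloxy)-3-bromo-2-hydroxy-6-methoxyphenyl]methyl}-2,6-dihydroxy-4-methoxyphenyl)methanone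
Product: 19 [2,4-bis(benzyloxy)-6-methylphenyl](3-{[4-(allyloxy)-2-(benzyloxy)-3-bromo-6-methoxyphenyl]methyl}-2,6-bis(benzyloxy)-4-methoxyphenyl)methanone
Conditions: BnBr, Cs2CO3, DMF, rt → 50 °C
Reagents that add atoms: benzyl bromide, BrCc1ccccc1
Why: Williamson O-benzylation of all three phenols as cesium phenoxides in DMF (favouring O- over C-alkylation), the allyl ether keeping the fourth oxygen distinct.

Step 13
Reactants: 19 [2,4-bis(benzyloxy)-6-methylphenyl](3-{[4-(allyloxy)-2-(benzyloxy)-3-bromo-6-methoxyphenyl]methyl}-2,6-bis(benzyloxy)-4-methoxyphenyl)methanone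
Product: 20 [2,4-bis(benzyloxy)-6-methylphenyl](2,6-bis(benzyloxy)-3-{[2-(benzyloxy)-3-bromo-4-hydroxy-6-methoxyphenyl]methyl}-4-methoxyphenyl)methanone
Conditions: Pd(PPh3)4 (5 mol %), morpholine, THF, rt
Reagents that add atoms: none
Why: Tsuji–Trost deallylation, in which zerovalent palladium ionises the aryl allyl ether and morpholine takes the allyl group, should leave the hindered aryl bromide and the benzyl ethers untouched.

Step 14
Reactants: 20 [2,4-bis(benzyloxy)-6-methylphenyl](2,6-bis(benzyloxy)-3-{[2-(benzyloxy)-3-bromo-4-hydroxy-6-methoxyphenyl]methyl}-4-methoxyphenyl)methanone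
Product: 23 3-(benzyloxy)-4-({2,4-bis(benzyloxy)-3-[2,4-bis(benzyloxy)-6-methylbenzoyl]-6-methoxyphenyl}methyl)-5-methoxy-2-(trimethylsilyl)phenyl trifluoromethanesulfonate, via trimethylsilyl ether 21 (not isolated), via lithium phenoxide 22 (not isolated)
Conditions: HMDS, THF, reflux, then evaporation; n-BuLi (1.05 equiv), THF, −100 → −80 °C; Tf2O, −100 → −80 °C; aq. NaHCO3
Reagents that add atoms: hexamethyldisilazane, C[Si](C)(C)N[Si](C)(C)C; trifluoromethanesulfonic anhydride, O=S(=O)(OS(=O)(=O)C(F)(F)F)C(F)(F)F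
Why: The standard route from 2-bromophenols to 2-(trimethylsilyl)aryl triflates: O-silylation, bromine–lithium exchange (expected to outpace addition to the four-fold ortho-substituted ketone at −100 °C), 1,3 O-to-C silyl shift (retro-Brook) and O-triflation of the phenoxide.

Step 15
Reactants: 5 2,4-dihydroxy-6-methylbenzaldehyde
Product: 24 4-(benzyloxy)-2-hydroxy-6-methylbenzaldehyde
Conditions: BnBr (1.05 equiv), K2CO3, MeCN, rt
Reagents that add atoms: benzyl bromide, BrCc1ccccc1
Why: Regioselective Williamson benzylation of the unchelated, more acidic 4-hydroxyl.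

Step 16
Reactants: 24 4-(benzyloxy)-2-hydroxy-6-methylbenzaldehyde
Product: 25 4-(benzyloxy)-2-methoxy-6-methylbenzaldehyde
Conditions: MeI, K2CO3, DMF, 40 °C
Reagents that add atoms: iodomethane, CI
Why: Williamson methylation of the remaining chelated phenol in DMF.

Step 17
Reactants: 25 4-(benzyloxy)-2-methoxy-6-methylbenzaldehyde
Product: 26 4-(benzyloxy)-2-methoxy-6-methylbenzoic acid
Conditions: NaClO2, NaH2PO4, 2-methyl-2-butene, t-BuOH–H2O, rt
Reagents that add atoms: sodium chlorite, [Na+].[O-]Cl=O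
Why: Pinnick oxidation converts the hindered electron-rich aldehyde into the acid, the alkene scavenging hypochlorous acid before it can chlorinate the ring.

Step 18
Reactants: 23 3-(benzyloxy)-4-({2,4-bis(benzyloxy)-3-[2,4-bis(benzyloxy)-6-methylbenzoyl]-6-methoxyphenyl}methyl)-5-methoxy-2-(trimethylsilyl)phenyl trifluoromethanesulfonate; 26 4-(benzyloxy)-2-methoxy-6-methylbenzoic acid
Product: 29 [2,4-bis(benzyloxy)-6-methylphenyl][2,6-bis(benzyloxy)-3-({2-(benzyloxy)-3-[4-(benzyloxy)-2-methoxy-6-methylbenzoyl]-4-hydroxy-6-methoxyphenyl}methyl)-4-methoxyphenyl]methanone, via cesium carboxylate 27 (not isolated), via aryne 28 (not isolated)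
Conditions: CsF (4 equiv), 26 (2 equiv), THF, 125 °C, sealed tube
Reagents that add atoms: none
Why: Fluoride removes the trimethylsilyl group of 23 with loss of triflate to give aryne 28 (C4–C5 of ring B) and deprotonates 26 to carboxylate 27; the carboxylate oxygen adds to C4, the C5 aryl anion attacks the neighbouring ester carbonyl, and the four-membered alkoxide opens to the C4 phenoxide, so C5–C(=O) and C4–O form in one operation and the two halves are joined. The closest known reaction is the fluoride-induced formal insertion of arynes from 2-silylaryl triflates into the C–O bond of carboxylic acids, which gives ortho-hydroxyaryl ketones (2-hydroxybenzophenones from benzoic acids). The only ring closed is the transient benzoxete, formed by 4-exo-trig addition and opened at once; no ring and no stereocentre remain from this step. The regioselectivity needed comes from the groups beside the triple bond: the C6 benzyloxy group withdraws inductively, so the aryne is attacked at C4 (next to the unsubstituted C3) with negative charge developing at C5 beside oxygen, as 3-alkoxybenzynes take nucleophiles meta to the oxygen. Chemoselectivity rests on all other phenols being benzylated, on the shielded ketone between rings A and C, on intramolecular acyl transfer outrunning protonation of the aryl anion, and on excess acid keeping carboxylate ahead of fluoride and of the product phenoxide as the aryne trap.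

Step 19
Reactants: 29 [2,4-bis(benzyloxy)-6-methylphenyl][2,6-bis(benzyloxy)-3-({2-(benzyloxy)-3-[4-(benzyloxy)-2-methoxy-6-methylbenzoyl]-4-hydroxy-6-methoxyphenyl}methyl)-4-methoxyphenyl]methanone
Product: 30 (2,4-dihydroxy-6-methylphenyl)[3-({2,4-dihydroxy-3-[4-hydroxy-2-methoxy-6-methylbenzoyl]-6-methoxyphenyl}methyl)-2,6-dihydroxy-4-methoxyphenyl]methanone
Conditions: H2 (1 atm), Pd/C (10 wt %), EtOAc–MeOH, rt
Reagents that add atoms: none
Why: Hydrogenolysis of the six benzyl ethers under neutral conditions should leave the hindered, hydrogen-bonded diaryl ketones, the methyl ethers and the diarylmethane bridge intact.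

## Compound list

1 | 5-methoxybenzene-1,3-diol | COc1cc(O)cc(O)c1 | starting material
2 | 1-methoxy-3,5-bis(methoxymethoxy)benzene | COCOc1cc(OC)cc(OCOC)c1 | intermediate
3 | [4-methoxy-2,6-bis(methoxymethoxy)phenyl]lithium | [Li]c1c(OCOC)cc(OC)cc1OCOC | intermediate
4 | 2-bromo-5-methoxy-1,3-bis(methoxymethoxy)benzene | COCOc1cc(OC)cc(OCOC)c1Br | intermediate
5 | 2,4-dihydroxy-6-methylbenzaldehyde | Cc1cc(O)cc(O)c1C=O | starting material
6 | 2,4-bis(benzyloxy)-6-methylbenzaldehyde | Cc1cc(OCc2ccccc2)cc(OCc2ccccc2)c1C=O | intermediate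
7 | bromo[4-methoxy-2,6-bis(methoxymethoxy)phenyl]magnesium | COCOc1cc(OC)cc(OCOC)c1[Mg]Br | intermediate
8 | [2,4-bis(benzyloxy)-6-methylphenyl][4-methoxy-2,6-bis(methoxymethoxy)phenyl]methanol (racemic) | COCOc1cc(OC)cc(OCOC)c1C(O)c1c(C)cc(OCc2ccccc2)cc1OCc1ccccc1 | intermediate
9 | [2,4-bis(benzyloxy)-6-methylphenyl][4-methoxy-2,6-bis(methoxymethoxy)phenyl]methanone | COCOc1cc(OC)cc(OCOC)c1C(=O)c1c(C)cc(OCc2ccccc2)cc1OCc1ccccc1 | intermediate
10 | [2,4-bis(benzyloxy)-6-methylphenyl](2,6-dihydroxy-4-methoxyphenyl)methanone | COc1cc(O)c(C(=O)c2c(C)cc(OCc3ccccc3)cc2OCc2ccccc2)c(O)c1 | intermediate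
11 | 2-bromo-5-methoxybenzene-1,3-diol | COc1cc(O)c(Br)c(O)c1 | intermediate
12 | N-[(3-bromo-2,4-dihydroxy-6-methoxyphenyl)methylidene]-N-methylmethanaminium chloride | C[N+](C)=Cc1c(OC)cc(O)c(Br)c1O.[Cl-] | intermediate
13 | 3-bromo-2,4-dihydroxy-6-methoxybenzaldehyde | COc1cc(O)c(Br)c(O)c1C=O | intermediate
14 | 4-(allyloxy)-3-bromo-2-hydroxy-6-methoxybenzaldehyde | COc1cc(OCC=C)c(Br)c(O)c1C=O | intermediate
15 | N-{[4-(allyloxy)-3-bromo-2-hydroxy-6-methoxyphenyl]methylidene}-N-methylmethanaminium acetate | C[N+](C)=Cc1c(OC)cc(OCC=C)c(Br)c1O.CC(=O)[O-] | intermediate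
16 | 3-(allyloxy)-2-bromo-6-[(dimethylamino)methyl]-5-methoxyphenol | COc1cc(OCC=C)c(Br)c(O)c1CN(C)C | intermediate
17 | 3-(allyloxy)-2-bromo-5-methoxy-6-methylidenecyclohexa-2,4-dien-1-one | O=C1C(Br)=C(OCC=C)C=C(OC)C1=C | intermediate
18 | [2,4-bis(benzyloxy)-6-methylphenyl](3-{[4-(allyloxy)-3-bromo-2-hydroxy-6-methoxyphenyl]methyl}-2,6-dihydroxy-4-methoxyphenyl)methanone | COc1cc(O)c(C(=O)c2c(C)cc(OCc3ccccc3)cc2OCc2ccccc2)c(O)c1Cc1c(OC)cc(OCC=C)c(Br)c1O | intermediate
19 | [2,4-bis(benzyloxy)-6-methylphenyl](3-{[4-(allyloxy)-2-(benzyloxy)-3-bromo-6-methoxyphenyl]methyl}-2,6-bis(benzyloxy)-4-methoxyphenyl)methanone | COc1cc(OCc2ccccc2)c(C(=O)c2c(C)cc(OCc3ccccc3)cc2OCc2ccccc2)c(OCc2ccccc2)c1Cc1c(OC)cc(OCC=C)c(Br)c1OCc1ccccc1 | intermediate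
20 | [2,4-bis(benzyloxy)-6-methylphenyl](2,6-bis(benzyloxy)-3-{[2-(benzyloxy)-3-bromo-4-hydroxy-6-methoxyphenyl]methyl}-4-methoxyphenyl)methanone | COc1cc(OCc2ccccc2)c(C(=O)c2c(C)cc(OCc3ccccc3)cc2OCc2ccccc2)c(OCc2ccccc2)c1Cc1c(OC)cc(O)c(Br)c1OCc1ccccc1 | intermediate
21 | [2,4-bis(benzyloxy)-6-methylphenyl][2,6-bis(benzyloxy)-3-({2-(benzyloxy)-3-bromo-6-methoxy-4-[(trimethylsilyl)oxy]phenyl}methyl)-4-methoxyphenyl]methanone | COc1cc(OCc2ccccc2)c(C(=O)c2c(C)cc(OCc3ccccc3)cc2OCc2ccccc2)c(OCc2ccccc2)c1Cc1c(OC)cc(O[Si](C)(C)C)c(Br)c1OCc1ccccc1 | intermediate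
22 | lithium 3-(benzyloxy)-4-({2,4-bis(benzyloxy)-3-[2,4-bis(benzyloxy)-6-methylbenzoyl]-6-methoxyphenyl}methyl)-5-methoxy-2-(trimethylsilyl)phenolate | [Li+].COc1cc(OCc2ccccc2)c(C(=O)c2c(C)cc(OCc3ccccc3)cc2OCc2ccccc2)c(OCc2ccccc2)c1Cc1c(OC)cc([O-])c([Si](C)(C)C)c1OCc1ccccc1 | intermediate
23 | 3-(benzyloxy)-4-({2,4-bis(benzyloxy)-3-[2,4-bis(benzyloxy)-6-methylbenzoyl]-6-methoxyphenyl}methyl)-5-methoxy-2-(trimethylsilyl)phenyl trifluoromethanesulfonate | COc1cc(OCc2ccccc2)c(C(=O)c2c(C)cc(OCc3ccccc3)cc2OCc2ccccc2)c(OCc2ccccc2)c1Cc1c(OC)cc(OS(=O)(=O)C(F)(F)F)c([Si](C)(C)C)c1OCc1ccccc1 | intermediate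
24 | 4-(benzyloxy)-2-hydroxy-6-methylbenzaldehyde | Cc1cc(OCc2ccccc2)cc(O)c1C=O | intermediate
25 | 4-(benzyloxy)-2-methoxy-6-methylbenzaldehyde | COc1cc(OCc2ccccc2)cc(C)c1C=O | intermediate
26 | 4-(benzyloxy)-2-methoxy-6-methylbenzoic acid | COc1cc(OCc2ccccc2)cc(C)c1C(=O)O | intermediate
27 | cesium 4-(benzyloxy)-2-methoxy-6-methylbenzoate | [Cs+].COc1cc(OCc2ccccc2)cc(C)c1C(=O)[O-] | intermediate
28 | [2,4-bis(benzyloxy)-6-methylphenyl](2,6-bis(benzyloxy)-3-{[2-(benzyloxy)-6-methoxy-3,4-didehydrophenyl]methyl}-4-methoxyphenyl)methanone (aryne) | COc1cc(OCc2ccccc2)c(C(=O)c2c(C)cc(OCc3ccccc3)cc2OCc2ccccc2)c(OCc2ccccc2)c1CC1=C(OCc2ccccc2)C#CC=C1OC | intermediate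
29 | [2,4-bis(benzyloxy)-6-methylphenyl][2,6-bis(benzyloxy)-3-({2-(benzyloxy)-3-[4-(benzyloxy)-2-methoxy-6-methylbenzoyl]-4-hydroxy-6-methoxyphenyl}methyl)-4-methoxyphenyl]methanone | COc1cc(OCc2ccccc2)c(C(=O)c2c(C)cc(OCc3ccccc3)cc2OCc2ccccc2)c(OCc2ccccc2)c1Cc1c(OC)cc(O)c(C(=O)c2c(C)cc(OCc3ccccc3)cc2OC)c1OCc1ccccc1 | intermediate
30 | (2,4-dihydroxy-6-methylphenyl)[3-({2,4-dihydroxy-3-[4-hydroxy-2-methoxy-6-methylbenzoyl]-6-methoxyphenyl}methyl)-2,6-dihydroxy-4-methoxyphenyl]methanone | COc1cc(O)c(C(=O)c2c(C)cc(O)cc2O)c(O)c1Cc1c(OC)cc(O)c(C(=O)c2c(C)cc(O)cc2OC)c1O | target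

## Step count and risks

Total step count: 19. Longest linear sequence: 12 steps (steps 1, 2, 7, 8, 9, 10, 11, 12, 13, 14, 18, 19).

Steps most likely to fail:

1. Step 18. The C5 aryl anion formed after carboxylate addition may be protonated faster than it attacks the doubly ortho-substituted ester carbonyl, which would stop the sequence at O-arylation; fluoride may also outcompete the hindered carboxylate for the aryne. The fallback sets out from 19 and aldehyde 25 and comes back at 29. Bromine–lithium exchange on 19 (n-BuLi, THF, −78 °C) gives the ring B aryllithium F1, which adds to 25 to give the racemic diarylcarbinol F2. IBX oxidation gives the allyl-protected ketone F3, and Pd(PPh3)4 with morpholine removes the allyl group to give 29.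

2. Step 14. Butyllithium may add to, or transfer an electron to, the diaryl ketone, or deprotonate a benzylic ether methylene, before bromine–lithium exchange and the O-to-C silyl shift are complete. The fallback sets out from 20 and comes back at 23, lowering the oxidation level of the ketone for the organolithium step. LiAlH4 (THF, 0 °C → rt) reduces 20 to the racemic benzhydrol F4, and HMDS converts both hydroxyl groups into the bis(trimethylsilyl) ether F5. n-BuLi at −100 °C followed by PhNTf2 gives the silyl triflate still carrying the carbinol silyl ether F6, aqueous acetic acid in THF frees the benzhydrol silyl triflate F7, and IBX in EtOAc gives 23.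

3. Step 11. The ortho-quinone methide may oligomerise, alkylate a phenol oxygen, or alkylate ring A twice instead of once on carbon. The fallback sets out from 14 and 10 and comes back at 18, replacing the thermal quinone methide by a cationic Friedel–Crafts benzylation. NaBH4 (MeOH, 0 °C) reduces 14 to the salicyl alcohol F8, which is added slowly to 10 (2 equiv) with catalytic BF3·OEt2 in 1,4-dioxane to give 18.

Further compounds
F1 | step 18 | [6-(allyloxy)-2-(benzyloxy)-3-({2,4-bis(benzyloxy)-3-[2,4-bis(benzyloxy)-6-methylbenzoyl]-6-methoxyphenyl}methyl)-4-methoxyphenyl]lithium | COc1cc(OCc2ccccc2)c(C(=O)c2c(C)cc(OCc3ccccc3)cc2OCc2ccccc2)c(OCc2ccccc2)c1Cc1c(OC)cc(OCC=C)c([Li])c1OCc1ccccc1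
F2 | step 18 | [2,4-bis(benzyloxy)-6-methylphenyl][3-({4-(allyloxy)-2-(benzyloxy)-3-[(4-(benzyloxy)-2-methoxy-6-methylphenyl)(hydroxy)methyl]-6-methoxyphenyl}methyl)-2,6-bis(benzyloxy)-4-methoxyphenyl]methanone (racemic) | COc1cc(OCc2ccccc2)c(C(=O)c2c(C)cc(OCc3ccccc3)cc2OCc2ccccc2)c(OCc2ccccc2)c1Cc1c(OC)cc(OCC=C)c(C(O)c2c(C)cc(OCc3ccccc3)cc2OC)c1OCc1ccccc1
F3 | step 18 | [2,4-bis(benzyloxy)-6-methylphenyl][3-({4-(allyloxy)-2-(benzyloxy)-3-[4-(benzyloxy)-2-methoxy-6-methylbenzoyl]-6-methoxyphenyl}methyl)-2,6-bis(benzyloxy)-4-methoxyphenyl]methanone | COc1cc(OCc2ccccc2)c(C(=O)c2c(C)cc(OCc3ccccc3)cc2OCc2ccccc2)c(OCc2ccccc2)c1Cc1c(OC)cc(OCC=C)c(C(=O)c2c(C)cc(OCc3ccccc3)cc2OC)c1OCc1ccccc1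
F4 | step 14 | [2,4-bis(benzyloxy)-6-methylphenyl](2,6-bis(benzyloxy)-3-{[2-(benzyloxy)-3-bromo-4-hydroxy-6-methoxyphenyl]methyl}-4-methoxyphenyl)methanol (racemic) | COc1cc(OCc2ccccc2)c(C(O)c2c(C)cc(OCc3ccccc3)cc2OCc2ccccc2)c(OCc2ccccc2)c1Cc1c(OC)cc(O)c(Br)c1OCc1ccccc1
F5 | step 14 | bis(trimethylsilyl) ether of F4 (phenol and carbinol oxygens silylated; racemic) | COc1cc(OCc2ccccc2)c(C(O[Si](C)(C)C)c2c(C)cc(OCc3ccccc3)cc2OCc2ccccc2)c(OCc2ccccc2)c1Cc1c(OC)cc(O[Si](C)(C)C)c(Br)c1OCc1ccccc1
F6 | step 14 | 3-(benzyloxy)-4-[(2,4-bis(benzyloxy)-3-{[2,4-bis(benzyloxy)-6-methylphenyl][(trimethylsilyl)oxy]methyl}-6-methoxyphenyl)methyl]-5-methoxy-2-(trimethylsilyl)phenyl trifluoromethanesulfonate (racemic) | COc1cc(OCc2ccccc2)c(C(O[Si](C)(C)C)c2c(C)cc(OCc3ccccc3)cc2OCc2ccccc2)c(OCc2ccccc2)c1Cc1c(OC)cc(OS(=O)(=O)C(F)(F)F)c([Si](C)(C)C)c1OCc1ccccc1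
F7 | step 14 | 3-(benzyloxy)-4-[(2,4-bis(benzyloxy)-3-{[2,4-bis(benzyloxy)-6-methylphenyl](hydroxy)methyl}-6-methoxyphenyl)methyl]-5-methoxy-2-(trimethylsilyl)phenyl trifluoromethanesulfonate (racemic) | COc1cc(OCc2ccccc2)c(C(O)c2c(C)cc(OCc3ccccc3)cc2OCc2ccccc2)c(OCc2ccccc2)c1Cc1c(OC)cc(OS(=O)(=O)C(F)(F)F)c([Si](C)(C)C)c1OCc1ccccc1
F8 | step 11 | 3-(allyloxy)-2-bromo-6-(hydroxymethyl)-5-methoxyphenol | COc1cc(OCC=C)c(Br)c(O)c1CO
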